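**Assumption:** the absolute configuration is taken exactly from the given SMILES, i.e. (1R,2S,5R,7S,9S,10S). Atom labels C1–C15 follow eudesmane numbering (C14 = CH2OH on C10, C15 = CH3 on C4, C11–C13 = isopropenyl on C7) and are used for every intermediate. α means on the same side as C14, β the opposite side.

## Retrosynthetic overview

1. Target ⇐ C14–O desilylation ⇐ C2 silyl ether exchanged for acetate ⇐ tigloylation of a 1-hydroxy-eudesmane whose only free OH comes from an epoxide oxygen.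
2. Decalin (second ring event): transannular anti-opening of a 1,10-epoxygermacra-4,11-diene by the 4,5-olefin (C5–C10 bond), then loss of H-3 to give the Δ3 olefin.
3. Ten-membered ring (first ring event, same flask): cation–olefin closure C6–C7 (farnesyl C1→C10) of an acyclic, pre-oxidised farnesyl chloride; proton loss gives the isopropenyl group.
4. Acyclic precursor ⇐ epoxy diol ⇐ (S,S)-enediol (CBS reduction, then matched Sharpless epoxidation) ⇐ E-enedione.
5. Enedione ⇐ oxidative opening of a 2,3,5-trisubstituted furan built from furan-3-ylmethanol, prenyl bromide and a C5 bromo-chloride from isoprene monoxide.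

## Route

Step 1
Reactants: 1 2-methyl-2-vinyloxirane
Product: 2 (E)-4-chloro-2-methylbut-2-en-1-ol
Conditions: TiCl4 (1.1 equiv), CH2Cl2, −85 °C; aq. HCl work-up
Reagents that add atoms: titanium tetrachloride, Cl[Ti](Cl)(Cl)Cl
Why: Lewis-acid-promoted SN2′ opening of the vinyl epoxide by chloride gives the E-trisubstituted allylic chloride, which later becomes the E-C4=C5 olefin and the C6 leaving group.

Step 2
Reactants: 2 (E)-4-chloro-2-methylbut-2-en-1-ol
Product: 3 (E)-1-bromo-4-chloro-2-methylbut-2-ene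
Conditions: PBr3 (0.4 equiv), Et2O, −10 → 0 °C
Reagents that add atoms: phosphorus tribromide, BrP(Br)Br
Why: SN2 bromination of the primary allylic alcohol differentiates the two allylic termini (C–Br reacts far faster than C–Cl with carbanions) without touching the olefin geometry.

Step 3
Reactants: 4 furan-3-ylmethanol; 5 1-bromo-3-methylbut-2-ene (prenyl bromide)
Product: 8 tert-butyl{[2-(3-methylbut-2-en-1-yl)furan-3-yl]methoxy}diphenylsilane, via dilithiated furanmethanol 6 (not isolated), via lithium alkoxide 7 (not isolated)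
Conditions: n-BuLi (2.2 equiv), THF, 0 °C; 5, −78 → 0 °C; then TBDPSCl, DMAP (cat.), rt
Reagents that add atoms: tert-butyl(chloro)diphenylsilane, CC(C)(C)[Si](Cl)(c1ccccc1)c1ccccc1
Why: Alkoxide-directed ortho-lithiation at furan C2, SN2 C-prenylation (rosefuran-type) and in situ O-silylation of the lithium alkoxide; no stereocentre is formed.

Step 4
Reactants: 8 tert-butyl{[2-(3-methylbut-2-en-1-yl)furan-3-yl]methoxy}diphenylsilane; 3 (E)-1-bromo-4-chloro-2-methylbut-2-ene
Product: 10 tert-butyl{[5-[(E)-4-chloro-2-methylbut-2-en-1-yl]-2-(3-methylbut-2-en-1-yl)furan-3-yl]methoxy}diphenylsilane, via 5-lithiofuran 9 (not isolated)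
Conditions: n-BuLi (1.1 equiv), THF, −78 → 0 °C; then 3, −78 °C → rt
Reagents that add atoms: none
Why: Lithiation of the only free furan α-position and chemoselective SN2 displacement of the allylic bromide (Br over Cl) assemble the full C15 chain with the E-C4=C5 geometry carried in from 3.

Step 5
Reactants: 10 tert-butyl{[5-[(E)-4-chloro-2-methylbut-2-en-1-yl]-2-(3-methylbut-2-en-1-yl)furan-3-yl]methoxy}diphenylsilane
Product: 12 (2E,6E)-7-{[tert-butyl(diphenyl)silyl]oxymethyl}-1-chloro-3,11-dimethyldodeca-2,6,10-triene-5,8-dione, via Z-enedione 11 (not isolated)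
Conditions: NBS (1.05 equiv), NaHCO3, acetone/H2O (10:1), −20 °C; then I2 (5 mol %), CH2Cl2, rt
Reagents that add atoms: water, O
Why: Oxidative ring opening of the 2,5-dialkylfuran (bromination/hydrolysis) unmasks the 1,4-enedione, and iodine-catalysed Z→E isomerisation gives the more stable trans-diacyl olefin, which fixes the E-C1=C10 geometry.

Step 6
Reactants: 12 (2E,6E)-7-{[tert-butyl(diphenyl)silyl]oxymethyl}-1-chloro-3,11-dimethyldodeca-2,6,10-triene-5,8-dione
Product: 13 (2E,5S,6E,8S)-7-{[tert-butyl(diphenyl)silyl]oxymethyl}-1-chloro-3,11-dimethyldodeca-2,6,10-triene-5,8-diol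
Conditions: (R)-Me-CBS (0.4 equiv), catecholborane (3 equiv), toluene/CH2Cl2, −78 °C
Reagents that add atoms: none
Why: Corey–Bakshi–Shibata 1,2-reduction of both enone carbonyls with the alkenyl group as the large substituent sets C2 and C9 (both S); the two centres have the same sense, so one catalyst enantiomer sets both.

Step 7
Reactants: 13 (2E,5S,6E,8S)-7-{[tert-butyl(diphenyl)silyl]oxymethyl}-1-chloro-3,11-dimethyldodeca-2,6,10-triene-5,8-diol
Product: 14 (2E,5S,6S,7S,8S)-7-{[tert-butyl(diphenyl)silyl]oxymethyl}-1-chloro-6,7-epoxy-3,11-dimethyldodeca-2,10-diene-5,8-diol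
Conditions: Ti(OiPr)4 (0.3 equiv), L-(+)-DIPT (0.36 equiv), t-BuOOH (2 equiv), 4 Å MS, CH2Cl2, −20 °C
Reagents that add atoms: tert-butyl hydroperoxide, CC(C)(C)OO
Why: Sharpless asymmetric epoxidation touches only the allylic-alcohol olefin; L-(+)-tartrate is matched with both (S)-carbinols and delivers oxygen anti (erythro) to C2–OH and C9–OH, setting C1 and C10.

Step 8
Reactants: 14 (2E,5S,6S,7S,8S)-7-{[tert-butyl(diphenyl)silyl]oxymethyl}-1-chloro-6,7-epoxy-3,11-dimethyldodeca-2,10-diene-5,8-diol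
Product: 16 (2E,5S,6S,7S,8S)-7-{[tert-butyl(diphenyl)silyl]oxymethyl}-1-chloro-6,7-epoxy-3,11-dimethyl-5-(triethylsilyloxy)dodeca-2,10-dien-8-yl acetate, via mono-TES ether 15 (not isolated)
Conditions: TESCl (1.05 equiv), i-Pr2NEt, DMAP (cat.), CH2Cl2, −40 → 0 °C; then Ac2O, 0 °C → rt
Reagents that add atoms: chlorotriethylsilane, CC[Si](Cl)(CC)CC; acetic anhydride, CC(=O)OC(C)=O
Why: Steric differentiation: the C2 hydroxyl (flanked by CH and CH2) is silylated before the C9 hydroxyl (next to fully substituted C10), which is then acetylated; the silyl ether at C2 cannot participate at the later C4 cation and the ester at C9 cannot trap the C11 cation.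

Step 9
Reactants: 16 (2E,5S,6S,7S,8S)-7-{[tert-butyl(diphenyl)silyl]oxymethyl}-1-chloro-6,7-epoxy-3,11-dimethyl-5-(triethylsilyloxy)dodeca-2,10-dien-8-yl acetate
Product: 18 (1R,2S,5R,7S,9S,10R)-9β-acetoxy-14-[tert-butyl(diphenyl)silyloxy]-2α-(triethylsilyloxy)eudesma-3,11-dien-1α-ol, via epoxygermacradiene 17 (not isolated)
Conditions: AgNTf2 (1.2 equiv), 2,6-di-tert-butyl-4-methylpyridine (2.5 equiv), CH2Cl2 (slow addition, ≤1 mM), −78 → −40 °C; then BF3·OEt2 (0.3 equiv), −78 → −30 °C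
Reagents that add atoms: none
Why: Proposed new method: Ag(I) abstracts the allylic chloride to give the E-allyl cation (C4–C6), which is captured at C6 by the distal prenyl olefin through a crown-like ten-membered transition state with the C9 acetoxy group and the nascent C7 side chain both pseudo-equatorial (7,9-cis, 7S), the hindered pyridine removing a methyl proton from the C11 cation to give the isopropenyl group; BF3 then opens the electron-poor epoxide at C10 with anti attack of C5 of the E-4,5-olefin in the crossed transannular array (inversion at C10, trans ring fusion, C1–O retained as the only free OH) and loss of H-3 gives the Δ3 olefin; the closest known reaction types are silver-promoted allyl-cation/olefin (prenyl-transfer) cyclisations, non-enzymatic tail-to-head terpene cyclisations and the acid-mediated transannular cyclisation of 1(10)-epoxygermacrenes to 1-hydroxyeudesmanes.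

Step 10
Reactants: 18 (1R,2S,5R,7S,9S,10R)-9β-acetoxy-14-[tert-butyl(diphenyl)silyloxy]-2α-(triethylsilyloxy)eudesma-3,11-dien-1α-ol
Product: 19 (1R,2S,5R,7S,9S,10S)-9β-acetoxy-14-[tert-butyl(diphenyl)silyloxy]-2α-(triethylsilyloxy)eudesma-3,11-dien-1α-yl (E)-2-methylbut-2-enoate
Conditions: tigloyl chloride, pyridine, DMAP (cat.), CH2Cl2, 0 °C → rt
Reagents that add atoms: tigloyl chloride, C/C=C(\C)C(Cl)=O
Why: DMAP-catalysed acylation of the single free hydroxyl (C1–OH from the epoxide) places the tiglate regiospecifically; the E-ester is the stable isomer and C1 is untouched.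

Step 11
Reactants: 19 (1R,2S,5R,7S,9S,10S)-9β-acetoxy-14-[tert-butyl(diphenyl)silyloxy]-2α-(triethylsilyloxy)eudesma-3,11-dien-1α-yl (E)-2-methylbut-2-enoate
Product: 21 (1R,2S,5R,7S,9S,10S)-2α,9β-diacetoxy-14-[tert-butyl(diphenyl)silyloxy]eudesma-3,11-dien-1α-yl (E)-2-methylbut-2-enoate, via C2 alcohol 20 (not isolated)
Conditions: PPTS (cat.), MeOH/CH2Cl2, 0 °C → rt; evaporate; then Ac2O, pyridine, DMAP (cat.), 0 °C
Reagents that add atoms: acetic anhydride, CC(=O)OC(C)=O
Why: Acid-catalysed methanolysis cleaves the secondary allylic triethylsilyl ether but not the primary tert-butyldiphenylsilyl ether, and the freed C2–OH is acetylated at once before any acyl migration (C2 configuration unchanged).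

Step 12
Reactants: 21 (1R,2S,5R,7S,9S,10S)-2α,9β-diacetoxy-14-[tert-butyl(diphenyl)silyloxy]eudesma-3,11-dien-1α-yl (E)-2-methylbut-2-enoate
Product: 22 (1R,2S,5R,7S,9S,10S)-2α,9β-diacetoxy-14-hydroxyeudesma-3,11-dien-1α-yl (E)-2-methylbut-2-enoate (CNP0267061.1)
Conditions: HF·pyridine, pyridine/THF, 0 °C → rt
Reagents that add atoms: none
Why: Fluoride-mediated silyl ether cleavage under buffered, non-basic conditions frees C14–OH without migration of the neighbouring esters.

## Compound list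

1 | 2-methyl-2-vinyloxirane (isoprene monoxide, racemic) | C=CC1(C)CO1 | starting material
2 | (E)-4-chloro-2-methylbut-2-en-1-ol | OC/C(C)=C/CCl | intermediate
3 | (E)-1-bromo-4-chloro-2-methylbut-2-ene | BrC/C(C)=C/CCl | intermediate
4 | furan-3-ylmethanol | OCc1ccoc1 | starting material
5 | 1-bromo-3-methylbut-2-ene (prenyl bromide) | CC(C)=CCBr | starting material
6 | lithium (2-lithiofuran-3-yl)methanolate | [Li]OCc1ccoc1[Li] | intermediate
7 | lithium [2-(3-methylbut-2-en-1-yl)furan-3-yl]methanolate | [Li]OCc1ccoc1CC=C(C)C | intermediate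
8 | tert-butyl{[2-(3-methylbut-2-en-1-yl)furan-3-yl]methoxy}diphenylsilane | CC(C)=CCc1occc1CO[Si](c1ccccc1)(c1ccccc1)C(C)(C)C | intermediate
9 | 5-lithio derivative of 8 | CC(C)=CCc1oc([Li])cc1CO[Si](c1ccccc1)(c1ccccc1)C(C)(C)C | intermediate
10 | tert-butyl{[5-[(E)-4-chloro-2-methylbut-2-en-1-yl]-2-(3-methylbut-2-en-1-yl)furan-3-yl]methoxy}diphenylsilane | CC(C)=CCc1oc(C/C(C)=C/CCl)cc1CO[Si](c1ccccc1)(c1ccccc1)C(C)(C)C | intermediate
11 | (2E,6Z)-7-{[tert-butyl(diphenyl)silyl]oxymethyl}-1-chloro-3,11-dimethyldodeca-2,6,10-triene-5,8-dione | CC(C)=CCC(=O)/C(CO[Si](c1ccccc1)(c1ccccc1)C(C)(C)C)=C\C(=O)C/C(C)=C/CCl | intermediate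
12 | (2E,6E)-7-{[tert-butyl(diphenyl)silyl]oxymethyl}-1-chloro-3,11-dimethyldodeca-2,6,10-triene-5,8-dione | CC(C)=CCC(=O)/C(CO[Si](c1ccccc1)(c1ccccc1)C(C)(C)C)=C/C(=O)C/C(C)=C/CCl | intermediate
13 | (2E,5S,6E,8S)-7-{[tert-butyl(diphenyl)silyl]oxymethyl}-1-chloro-3,11-dimethyldodeca-2,6,10-triene-5,8-diol | CC(C)=CC[C@H](O)/C(CO[Si](c1ccccc1)(c1ccccc1)C(C)(C)C)=C/[C@@H](O)C/C(C)=C/CCl | intermediate
14 | (2E,5S,6S,7S,8S)-7-{[tert-butyl(diphenyl)silyl]oxymethyl}-1-chloro-6,7-epoxy-3,11-dimethyldodeca-2,10-diene-5,8-diol | CC(C)=CC[C@H](O)[C@]2(CO[Si](c1ccccc1)(c1ccccc1)C(C)(C)C)O[C@H]2[C@@H](O)C/C(C)=C/CCl | intermediate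
15 | 5-O-triethylsilyl ether of 14 (8-OH free) | CC(C)=CC[C@H](O)[C@]2(CO[Si](c1ccccc1)(c1ccccc1)C(C)(C)C)O[C@H]2[C@@H](O[Si](CC)(CC)CC)C/C(C)=C/CCl | intermediate
16 | 5-O-triethylsilyl ether 8-O-acetate of 14 | CC(C)=CC[C@H](OC(C)=O)[C@]2(CO[Si](c1ccccc1)(c1ccccc1)C(C)(C)C)O[C@H]2[C@@H](O[Si](CC)(CC)CC)C/C(C)=C/CCl | intermediate
17 | (1S,2S,4E,7S,9S,10S)-9-acetoxy-14-[tert-butyl(diphenyl)silyloxy]-1,10-epoxy-2-(triethylsilyloxy)germacra-4,11-diene | C=C(C)[C@@H]1C[C@H](OC(C)=O)[C@]2(CO[Si](c3ccccc3)(c3ccccc3)C(C)(C)C)O[C@H]2[C@@H](O[Si](CC)(CC)CC)C/C(C)=C/C1 | intermediate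
18 | (1R,2S,5R,7S,9S,10R)-9β-acetoxy-14-[tert-butyl(diphenyl)silyloxy]-2α-(triethylsilyloxy)eudesma-3,11-dien-1α-ol (5β-H, 7β-isopropenyl) | C=C(C)[C@@H]1C[C@H](OC(C)=O)[C@@]2(CO[Si](c3ccccc3)(c3ccccc3)C(C)(C)C)[C@H](C1)C(C)=C[C@H](O[Si](CC)(CC)CC)[C@@H]2O | intermediate
19 | 1-O-tiglate of 18 | C=C(C)[C@@H]1C[C@H](OC(C)=O)[C@@]2(CO[Si](c3ccccc3)(c3ccccc3)C(C)(C)C)[C@H](C1)C(C)=C[C@H](O[Si](CC)(CC)CC)[C@@H]2OC(=O)/C(C)=C/C | intermediate
20 | 9β-acetoxy-14-[tert-butyl(diphenyl)silyloxy]-2α-hydroxyeudesma-3,11-dien-1α-yl tiglate | C=C(C)[C@@H]1C[C@H](OC(C)=O)[C@@]2(CO[Si](c3ccccc3)(c3ccccc3)C(C)(C)C)[C@H](C1)C(C)=C[C@H](O)[C@@H]2OC(=O)/C(C)=C/C | intermediate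
21 | 2α,9β-diacetoxy-14-[tert-butyl(diphenyl)silyloxy]eudesma-3,11-dien-1α-yl tiglate | C=C(C)[C@@H]1C[C@H](OC(C)=O)[C@@]2(CO[Si](c3ccccc3)(c3ccccc3)C(C)(C)C)[C@H](C1)C(C)=C[C@H](OC(C)=O)[C@@H]2OC(=O)/C(C)=C/C | intermediate
22 | (1R,2S,5R,7S,9S,10S)-2α,9β-diacetoxy-14-hydroxyeudesma-3,11-dien-1α-yl (E)-2-methylbut-2-enoate (CNP0267061.1) | C=C(C)[C@@H]1C[C@H](OC(C)=O)[C@@]2(CO)[C@H](C1)C(C)=C[C@H](OC(C)=O)[C@@H]2OC(=O)/C(C)=C/C | target

## Summary and risks

Total step count: 12.
Longest linear sequence: 11 steps (1 → 2 → 3 → 10 → 12 → 13 → 14 → 16 → 18 → 19 → 21 → 22; the furan arm 4 → 8 → 10 is one step shorter).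

**Step 9 (most likely to fail).** The allyl cation may lose a proton to a diene, or be captured by the epoxide oxygen, before the ten-membered ring closes. The 7,9-cis preference is conformational, not enforced. The C4 cation may also give the Δ4(15) isomer beside Δ3. Fallback, from 16 back to 17, closing the same C6–C7 bond by a metal-mediated carbonyl allylation: Ganem oxidation of the allylic chloride (NMO, MeCN) gives the E-enal F1. Ene-type chlorination of the prenyl terminus (Ca(OCl)2, CO2, CH2Cl2/H2O) gives the chloro-enal F2. Pd(PPh3)4/Et2Zn umpolung allylation at high dilution gives the macrocyclic C6 alcohol F3, from which the 7S isomer is separated. ClCO2Me/pyridine gives the allylic carbonate F4, and Pd(PPh3)4/Bu3SnH hydrogenolysis (hydride to the less substituted terminus C6) gives 17, now isolated. BF3·OEt2 then converts 17 into 18 as in the second stage of step 9.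

**Step 7.** The trisubstituted olefin carries three allylic oxygens and a bulky silyl ether, so the titanium epoxidation may be very slow. Fallback, from 12 back to 14, epoxidising before reducing: catalytic asymmetric nucleophilic (Weitz–Scheffer) epoxidation of the enedione (La(OiPr)3/BINOL/Ph3As=O, t-BuOOH, ligand antipode chosen for the required epoxide) gives the trans-epoxy diketone F5. Zn(BH4)2 in Et2O at −30 °C then reduces both ketones under chelation control to the erythro,erythro diol 14.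

**Step 4.** n-BuLi may deprotonate the doubly activated furfuryl/allylic CH2 (C8) instead of furan C5. Fallback, from 8 back to 10, without an organolithium: iridium-catalysed C–H borylation at the free α-position ([Ir(OMe)(cod)]2, dtbpy, B2pin2) gives the furyl boronate F6. Suzuki–Miyaura allylation with 3 (Pd(PPh3)4, K3PO4, THF/H2O; the C–Br end reacts and coupling occurs at the CH2 terminus) gives 10.

## Further compounds

F1 | step 9 | (2E,5S,6S,7S,8S)-8-acetoxy-7-{[tert-butyl(diphenyl)silyl]oxymethyl}-6,7-epoxy-3,11-dimethyl-5-(triethylsilyloxy)dodeca-2,10-dienal | CC(C)=CC[C@H](OC(C)=O)[C@]2(CO[Si](c1ccccc1)(c1ccccc1)C(C)(C)C)O[C@H]2[C@@H](O[Si](CC)(CC)CC)C/C(C)=C/C=O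
F2 | step 9 | 10-chloro-11(12)-ene analogue of F1 (secondary allylic chloride, epimers at C10 of the chain) | C=C(C)C(Cl)C[C@H](OC(C)=O)[C@]2(CO[Si](c1ccccc1)(c1ccccc1)C(C)(C)C)O[C@H]2[C@@H](O[Si](CC)(CC)CC)C/C(C)=C/C=O
F3 | step 9 | 6-hydroxy derivative of 17 (macrocyclic homoallylic alcohol, C6 epimers) | C=C(C)[C@@H]1C[C@H](OC(C)=O)[C@]2(CO[Si](c3ccccc3)(c3ccccc3)C(C)(C)C)O[C@H]2[C@@H](O[Si](CC)(CC)CC)C/C(C)=C/C1O
F4 | step 9 | 6-O-methoxycarbonyl derivative of F3 | C=C(C)[C@@H]1C[C@H](OC(C)=O)[C@]2(CO[Si](c3ccccc3)(c3ccccc3)C(C)(C)C)O[C@H]2[C@@H](O[Si](CC)(CC)CC)C/C(C)=C/C1OC(=O)OC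
F5 | step 7 | (2E,6R,7R)-7-{[tert-butyl(diphenyl)silyl]oxymethyl}-1-chloro-6,7-epoxy-3,11-dimethyldodeca-2,10-diene-5,8-dione | CC(C)=CCC(=O)[C@]2(CO[Si](c1ccccc1)(c1ccccc1)C(C)(C)C)O[C@H]2C(=O)C/C(C)=C/CCl
F6 | step 4 | tert-butyl{[2-(3-methylbut-2-en-1-yl)-5-(4,4,5,5-tetramethyl-1,3,2-dioxaborolan-2-yl)furan-3-yl]methoxy}diphenylsilane | CC(C)=CCc1oc(B2OC(C)(C)C(C)(C)O2)cc1CO[Si](c1ccccc1)(c1ccccc1)C(C)(C)C
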